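## Retrosynthetic overview
1. Sartorypyrone D comes from C3‑allylation of triacetic acid lactone (TAL) with the monocyclic allylic bromide 13.
2. The cyclohexane ring, the exocyclic methylene and the C5 stereocentre come from one light‑driven Ti/Co radical cycloisomerisation of (14S)‑14,15‑epoxy‑geranylgeranyl TBS ether 10. It is the only carbocycle‑forming step.
3. Epoxide 10 comes from diol 9 by sulfonylation and SN2 closure, which inverts C14.
4. Diol 9 comes from Cu‑catalysed opening of the (R)‑epoxy alcohol 8 by the allylic Grignard of 12‑bromofarnesyl TBS ether 4. Compound 8 comes from (R)‑glycerate acetonide 5 by MeMgBr addition, acetonide hydrolysis and epoxide closure. Compound 4 comes from farnesol by SeO2 oxidation of the terminal E‑methyl.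

*Assumption: (E,E)‑farnesol, methyl (R)‑2,2‑dimethyl‑1,3‑dioxolane‑4‑carboxylate (D‑mannitol‑derived) and TAL are purchased. The ring OH is left unprotected from Step 9 on.*

## Route

**Step 1**
Reactants: 1 (2E,6E)‑farnesol
Product: 2 farnesyl TBS ether
Conditions: TBSCl, imidazole, DMF, 0 °C → rt
Reagents that add atoms: TBSCl, CC(C)(C)[Si](C)(C)Cl
Why: silyl protection of the primary alcohol makes it compatible with the later Grignard chemistry.

**Step 2**
Reactants: 2
Product: 3 (2E,6E,10E)‑12‑hydroxy‑farnesyl TBS ether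
Conditions: SeO2 (5 mol%), t‑BuOOH, CH2Cl2, 0 °C → rt
Reagents that add atoms: tert‑butyl hydroperoxide, CC(C)(C)OO (the oxygen source)
Why: Sharpless–Umbreit allylic oxidation hits the most electron‑rich terminal isopropylidene and its E (trans) methyl, so the new CH2 is trans to the chain. This fixes the alkene geometry needed for the chair cyclisation.

**Step 3**
Reactants: 3
Product: 4 (2E,6E,10E)‑12‑bromo‑farnesyl TBS ether
Conditions: PPh3, CBr4, CH2Cl2, 0 °C; used crude
Reagents that add atoms: CBr4, BrC(Br)(Br)Br (the bromine source)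
Why: Appel bromination converts the primary allylic alcohol to the bromide by SN2 without alkene transposition.

**Step 4**
Reactants: 5 methyl (R)‑2,2‑dimethyl‑1,3‑dioxolane‑4‑carboxylate
Product: 6 (R)‑2‑[(4R)‑2,2‑dimethyl‑1,3‑dioxolan‑4‑yl]propan‑2‑ol
Conditions: MeMgBr (3 equiv), THF, 0 °C → rt
Reagents that add atoms: methylmagnesium bromide, C[Mg]Br (two Me groups are added)
Why: double Grignard addition to the ester builds the gem‑dimethyl carbinol carbon C4. The carbinol stereocentre C3 is untouched and carries the chirality from the purchased ester.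

**Step 5**
Reactants: 6
Product: 7 (R)‑3‑methylbutane‑1,2,3‑triol
Conditions: Dowex 50W‑H+, MeOH, rt
Reagents that add atoms: none
Why: acid‑catalysed trans‑ketalisation removes the acetonide with no bond change at C3.

**Step 6**
Reactants: 7
Product: 8 (R)‑2‑(oxiran‑2‑yl)propan‑2‑ol
Conditions: TsCl (1.05 equiv), pyridine, CH2Cl2, 0 °C; then K2CO3, MeOH, 0 °C; product kept as an Et2O solution (volatile)
Reagents that add atoms: none (Ts is lost)
Why: the primary OH is tosylated selectively, then the secondary alkoxide closes the terminal epoxide (3‑exo‑tet) with retention at C3.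

**Step 7**
Reactants: 4 and 8
Product: 9 1‑O‑TBS‑(2E,6E,10E,14R)‑3,7,11,15‑tetramethylhexadeca‑2,6,10‑triene‑1,14,15‑triol
Conditions: 4, Mg, THF, −10 °C to make the allylic Grignard; then CuI (10 mol%), 8, THF, −30 → 0 °C
Reagents that add atoms: none
Why: Cu‑catalysed SN2 opening of a 2,3‑epoxy alcohol occurs at the distal terminal carbon and is α‑selective for a geranyl‑type Grignard; this joins C12–C13 of the C20 chain and leaves C14 untouched.

**Step 8**
Reactants: 9
Product: 10 (2E,6E,10E,14S)‑14,15‑epoxy‑3,7,11,15‑tetramethylhexadeca‑2,6,10‑trien‑1‑ol TBS ether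
Conditions: TsCl, Et3N, DMAP, CH2Cl2, 0 °C → rt; then K2CO3, MeOH, rt
Reagents that add atoms: none
Why: only the secondary OH is sulfonylated, and the tertiary alkoxide then displaces it in a 3‑exo‑tet SN2 that inverts C14, so the (R)‑diol gives the (S)‑epoxide.

**Step 9**
Reactants: 10
Product: 11 TBS ether of (2E,6E)‑3,7‑dimethyl‑9‑[(1R,3S)‑3‑hydroxy‑2,2‑dimethyl‑6‑methylidenecyclohexyl]nona‑2,6‑dien‑1‑ol
Conditions: Cp2TiCl2 (10 mol%), Co(dmgH)2pyCl (5 mol%), 4CzIPN (2 mol%), collidine and collidine·HCl (0.3 equiv each), Hantzsch ester (0.3 equiv), MeCN/THF, 455 nm LEDs, 25 °C, 0.02 M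
Reagents that add atoms: none (net isomerisation)
Why: Proposed new method: photoreduced Cp2TiCl opens the epoxide to the tertiary C4 radical (C3–O–Ti is retained), which closes 6‑endo through a chair transition state onto the E‑alkene with C6 equatorial, setting C5(R) cis to C3‑OH(S); the tertiary C10 radical is then trapped by Co(II) (about 10^8–10^9 M⁻¹s⁻¹, faster than a second 6‑endo closure onto the C8=C9 alkene), and Co removes H from the methyl to give the exocyclic methylene, with Co(III)–H releasing the free alcohol and turning over Ti; the closest known reactions are Cuerva–Oltra Cp2TiCl epoxypolyene radical cyclisation and cobaloxime‑catalysed radical desaturation, and the new element is stopping the cascade after one ring.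

**Step 10**
Reactants: 11
Product: 12 (2E,6E)‑3,7‑dimethyl‑9‑[(1R,3S)‑3‑hydroxy‑2,2‑dimethyl‑6‑methylidenecyclohexyl]nona‑2,6‑dien‑1‑ol
Conditions: TBAF, THF, 0 °C
Reagents that add atoms: none
Why: fluoride cleaves the primary silyl ether and leaves the stereocentres, alkenes and ring OH intact.

**Step 11**
Reactants: 12
Product: 13 the corresponding allylic bromide, (1R,3S)‑ring with a (2E,6E)‑9‑bromo‑nona‑2,6‑dienyl‑type chain (C14–Br)
Conditions: PPh3, CBr4, CH2Cl2, −10 → 0 °C; used crude
Reagents that add atoms: CBr4, BrC(Br)(Br)Br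
Why: Appel conditions brominate the unhindered primary allylic OH selectively over the hindered secondary ring OH.

**Step 12**
Reactants: 13 and 14 triacetic acid lactone (4‑hydroxy‑6‑methyl‑2H‑pyran‑2‑one)
Product: 15 sartorypyrone D
Conditions: K2CO3, KI (cat.), acetone, 45 °C
Reagents that add atoms: none
Why: the ambident pyranone enolate is C‑alkylated at C3 by the primary allylic bromide in an SN2 reaction with E‑alkene retention; no stereocentre is touched.

## Compound list
1 | (2E,6E)‑farnesol | CC(C)=CCC/C(C)=C/CC/C(C)=C/CO | starting material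
2 | farnesyl TBS ether | CC(C)=CCC/C(C)=C/CC/C(C)=C/CO[Si](C)(C)C(C)(C)C | intermediate
3 | 12‑hydroxyfarnesyl TBS ether | OC/C(C)=C/CC/C(C)=C/CC/C(C)=C/CO[Si](C)(C)C(C)(C)C | intermediate
4 | 12‑bromofarnesyl TBS ether | BrC/C(C)=C/CC/C(C)=C/CC/C(C)=C/CO[Si](C)(C)C(C)(C)C | intermediate
5 | methyl (R)‑2,2‑dimethyl‑1,3‑dioxolane‑4‑carboxylate | COC(=O)[C@H]1COC(C)(C)O1 | starting material
6 | (R)‑2‑[(4R)‑2,2‑dimethyl‑1,3‑dioxolan‑4‑yl]propan‑2‑ol | CC(C)(O)[C@H]1COC(C)(C)O1 | intermediate
7 | (R)‑3‑methylbutane‑1,2,3‑triol | CC(C)(O)[C@H](O)CO | intermediate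
8 | (R)‑2‑(oxiran‑2‑yl)propan‑2‑ol | CC(C)(O)[C@H]1CO1 | intermediate
9 | C20 diol TBS ether (14R) | CC(C)(O)[C@H](O)CC/C(C)=C/CC/C(C)=C/CC/C(C)=C/CO[Si](C)(C)C(C)(C)C | intermediate
10 | (14S)‑14,15‑epoxy‑geranylgeranyl TBS ether | CC1(C)O[C@H]1CC/C(C)=C/CC/C(C)=C/CC/C(C)=C/CO[Si](C)(C)C(C)(C)C | intermediate
11 | monocyclic TBS ether | C=C1CC[C@H](O)C(C)(C)[C@@H]1CC/C(C)=C/CC/C(C)=C/CO[Si](C)(C)C(C)(C)C | intermediate
12 | monocyclic allylic alcohol | C=C1CC[C@H](O)C(C)(C)[C@@H]1CC/C(C)=C/CC/C(C)=C/CO | intermediate
13 | monocyclic allylic bromide | C=C1CC[C@H](O)C(C)(C)[C@@H]1CC/C(C)=C/CC/C(C)=C/CBr | intermediate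
14 | triacetic acid lactone | CC1=CC(O)=CC(=O)O1 | starting material
15 | sartorypyrone D | C=C1CC[C@H](O)C(C)(C)[C@@H]1CC/C(C)=C/CC/C(C)=C/Cc1c(O)cc(C)oc1=O | target

## Totals
Total steps: 12. Longest linear sequence: 9 (1→2→3→9→10→11→12→13→15, or 5→6→7→8→9→10→11→12→13→15 counted as steps 4–12).

## Three steps most likely to fail
1. **Step 9 (proposed new step).** Over‑cyclisation onto the C8=C9 alkene, or Co–H isomerisation of the exocyclic alkene, would give bicyclic or endocyclic products.
   *Fallback (known chemistry):* couple 8 with the Grignard of the (E)‑4‑bromo‑2‑methylbut‑2‑enyl TBS ether (a C5 building block) instead of 4, giving an epoxygeranyl‑type substrate with one alkene. Cyclise it with stoichiometric Cp2TiCl/collidine/Zn (Cuerva–Oltra), then attach the C7–C14 tail by Cu‑catalysed coupling of the ring‑CH2MgBr with 8‑bromogeranyl TBS ether, and finish with Steps 10–12.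
2. **Step 7.** The Grignard can form Wurtz dimers or react at the γ‑carbon, and Payne isomerisation of the epoxy alcohol would give the wrong connectivity.
   *Fallback:* use a Julia‑type route. Convert 4 to the allylic sulfone (PhSO2Na), deprotonate it and open epoxide 8 with BF3·OEt2, then remove the sulfone with Pd(dppp)Cl2/LiBEt3H to give 9.
3. **Step 12.** O‑alkylation of the pyranone, or bromide decomposition, competes with C3‑alkylation.
   *Fallback:* use a Pd(0) π‑allyl route: convert 12 to its methyl carbonate and react it with TAL under Pd(PPh3)4 catalysis for C3 allylation.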